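## The problem

The target (30) is the 3‑hydroxy‑4‑methoxybenzoate of a cis‑fused bicyclo[5.3.0]decane diol. Locants used here: C1 is the quaternary ring‑fusion carbon carrying a methyl group, C2 and C3 are methylenes, C4 is the isopropyl carbinol, C5 is the ring‑fusion CH, C6 carries the acyloxy group, C7=C8 is the ring alkene with a methyl on C8, and C9 and C10 are methylenes leading back to C1. Four stereocentres must be controlled, three of them contiguous (C4, C5, C6) and one an all‑carbon quaternary centre (C1). C1 has no handle for later correction, so it must be set absolutely when its last C–C bond forms. The other three can be relayed from it: C5 is epimerisable whenever C4 or C6 is a carbonyl, C4 follows from the face on which a nucleophile meets a C4 ketone of the cis‑fused bicycle, and C6 can be set by a reduction steered by the C4 hydroxyl. The ring fusion is cis, which a seven‑ring ketone next to an angular‑methyl junction is not expected to favour, whereas a five‑ring ketone is. Several groups restrict the conditions: a β‑hydroxy ketone (C4–OH with a C6 carbonyl) can undergo retro‑aldol cleavage or dehydration, a C4 ketone with an oxygen on C6 can eliminate to a dienone, the allylic benzoate ionises under acid and would not survive hydrogenolysis, and the free phenol and the trisubstituted alkene rule out strong base and hydrogenation late in the route. The feature that opens the structure is in the seven‑membered ring: the oxygen on C6 and the carbon substituent on C8 are 1,3‑related, and C1 is joined to C8 through C9–C10. That is the imprint of a 2‑oxygenated diene (C7=C6–C5=C1, with the C5=C1 half inside the five‑membered ring) united with a three‑carbon vinylcarbene unit (C8–C9–C10) that carries an ester on C8.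

## Retrosynthesis

**Ester bond.** The O–acyl bond at C6 is cut first, giving diol 25 and the silyl‑protected acid 28 (from isovanillic acid 26), with 29 as the protected ester. Making the allylic benzoate last keeps this acid‑ and reduction‑sensitive group out of every earlier step. The forward reaction must acylate a secondary allylic hydroxyl with retention in the presence of a tertiary one, which sterics should ensure.

**C6–H bond.** Diol 25 is traced to β‑hydroxy enone 24. Setting C6 last lets the C4 hydroxyl, already in place and on the required side, steer the hydride through a boron chelate. Setting C6 earlier would tie its configuration to a ring fusion that is not yet fixed. Enone 24 comes from diol 23 (C6 epimers) by oxidation, and 23 from silyl ether 22. The forward reduction must be 1,2‑selective and must not disturb the β‑hydroxy ketone.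

**C4–isopropyl bond.** Carbinol 22 is cut to cis‑fused cyclopentanone 21 and an isopropyl nucleophile. The alternative order, adding the isopropyl group while C5 is still sp2, would leave the C4 face controlled only by the remote C1 substituents. On 21 the seven‑membered ring attached at C5 shields one face. The forward step needs a weakly basic organometallic reagent, because the ketone is hindered and enolisable.

**Ring fusion (C5–H).** Ketone 21 is traced to ketal 20. C5 is deliberately not fixed while C6 is a ketone. Instead, the C6 carbonyl is temporarily reduced and silylated (19, 20), so that C5 can equilibrate next to the five‑ring C4 ketone, where a cis junction beside an angular methyl is the stable arrangement. The price is a placeholder stereocentre at C6, erased later at 24. The C8 methyl is taken back to the ester of 16 through diol 17 and alcohol 19, since an ester on C8 is what the key step delivers.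

**Enone ester.** Keto ester 16 comes from silyl enol ether 14 by desilylation (to 15) and movement of the C8=C9 alkene into conjugation. This adjustment is needed because the key step places the alkene one position away from where the target has it. The ester on C8 makes the conjugated isomer the thermodynamic one.

**Key cut.** Cycloheptadiene 14 is disconnected at C7–C8 and C1–C10 into siloxydiene 8 and methyl 2‑diazobut‑3‑enoate 12, by way of cis‑divinylcyclopropane 13 (bonds C7–C8 and C6–C8, the latter broken again). Cutting here removes the seven‑membered ring and the quaternary centre in one operation. It leaves an achiral cyclopentene and a four‑carbon diazo ester, and places the source of absolute configuration in a catalyst. The forward reaction must be site‑selective for the terminal enol ether, enantioselective, and must drive a Cope rearrangement onto a fully substituted alkene terminus.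

**Building blocks.** Diene 8 is the silyl enol ether of methyl ketone 6, which comes from bromo ketal 4 by lithiation and acetylation, and 4 from 3‑methylcyclopent‑2‑en‑1‑one 1 by way of bromo enone 3. Diazo ester 12 comes from methyl acetoacetate 9 through 10 and 11. All are standard operations on simple materials.

## Roads not taken

**Alternative 1:** The cut is at C1–C5 and C9–C10, opening both rings to the acyclic ene–vinylcyclopropane A2. Forward, [Rh(CO)2Cl]2 (a monovalent rhodium dimer) would mediate an intramolecular [5+2] cycloaddition of the vinylcyclopropane (C5=C6 with cyclopropane carbons C7–C9) onto the tethered 1,1‑disubstituted alkene (C1=C10), giving hydroazulene A1.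
- Merits: both rings form in one step; the three‑atom tether normally enforces a cis junction; the C4 carbinol is present from the start, so C4, C5 and C1 are related in a single event. In this respect the route is better than the chosen plan, which needs an equilibration and an addition to reach the same three centres.
- Weak points: the alkene partner is 1,1‑disubstituted and must create the quaternary carbon, which is the slow case for this cycloaddition. The methyl‑substituted cyclopropane can open at either distal bond. A1 has no oxygen at C6, so a late allylic oxidation with alkene transposition would have to find the right position and face. All chirality rests on an enantiopure tertiary carbinol flanked by two similar chains, which is hard to make.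
- Comparison: the chosen plan carries the C6 oxygen through the key step and takes its absolute configuration from a catalyst acting on an achiral diene; these are the advantages it sets against the better relay of C4/C5 in A1.

**Alternative 2:** The cut is at C5–C6 and C1–C10, giving cyclobutanone A3, followed later by a C6–C7 bond formation with cleavage of C6–C10. Forward, amide A4 would be converted into a keteniminium salt (Tf2O, 2,4,6‑collidine) and added to the trisubstituted alkene of silyl ether A5; hydrolysis gives A3, whose bromoalkyl chain is then used for a three‑carbon radical ring expansion.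
- Merits: keteniminium [2+2] additions tolerate hindered, unactivated alkenes, so the quaternary C1 is formed by a more forgiving reaction than a Cope rearrangement with an inside methyl; on this point the alternative is stronger. The C6 carbonyl and a cis ring junction arrive together.
- Weak points: facial control must come from the quaternary C4 centre of A5, whose two substituents (silyloxy and isopropyl) are both large. The ring expansion must cleave C6–C10 and not C6–C5, two bonds that give similar secondary radicals. The C7=C8 alkene must still be introduced regioselectively next to a ketone that has another enolisable side. A5 needs its own asymmetric synthesis.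
- Comparison: the route is longer and its selectivity problems come after the key step. The chosen plan forms the seven‑membered ring directly and has its risk concentrated in one step with a clear mechanistic remedy.

**Alternative 3:** The cut is at C1–C2, opening the five‑membered ring to the cross‑conjugated silylvinyl ketone A7 built on a preformed cycloheptadiene. Forward, FeCl3 would induce a silicon‑directed Nazarov cyclisation to the cis‑fused cyclopentenone A6.
- Merits: the cis junction comes directly from the cyclisation and needs no equilibration, which is better than the chosen plan. Silicon fixes the position of the new alkene. The C6 epimer that results could be corrected during esterification by a Mitsunobu inversion, which costs no extra step.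
- Weak points: the pentadienyl cation has an allylic silyloxy group on the carbon next to its terminus, which invites ionisation or elimination under FeCl3. Closure onto a fully substituted terminus is slow. Torquoselectivity depends on that same labile C6 centre, which is also the only source of chirality and must be made enantiopure on a cycloheptadiene. The isopropyl carbinol still requires conjugate reduction and the same ketone addition as in the chosen plan.
- Comparison: the chosen plan is convergent from two simple fragments and creates C1 under catalyst control; against this it has to set the extra steps that fix the ring fusion.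

Key step: step 8

Remarks before the steps:
- Locants: the discussion uses C1–C10 as defined above; systematic names use hydroazulene locants (C1 = 8a, C2 = 1, C3 = 2, C4 = 3, C5 = 3a, C6 = 4, C7 = 5, C8 = 6, C9 = 7, C10 = 8).
- Catalyst: Rh2(R‑DOSP)4 is dirhodium tetrakis[(R)‑N‑(4‑dodecylphenylsulfonyl)prolinate], a divalent rhodium carboxylate dimer.
- Assumption: its sense of induction is taken from the accepted model for donor/acceptor carbenoid cyclopropanation of terminal alkenes, which predicts cyclopropane 13 as drawn; if the siloxydiene responds in the opposite sense, Rh2(S‑DOSP)4 is used with no other change.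
- Placeholder centres: C5 in 15–20 and C6 in 17–23 are not controlled and are carried as epimers; their SMILES leave these centres undefined. C5 is reset in step 13 and C6 in steps 16 and 17.

Step 1
Reactants: 1 3-methylcyclopent-2-en-1-one
Product: 3 2-bromo-3-methylcyclopent-2-en-1-one, via 2,3-dibromo-3-methylcyclopentan-1-one 2 (not isolated)
Conditions: Br2, CH2Cl2, 0 °C; then Et3N, 0 °C to rt
Reagents that add atoms: bromine, BrBr
Why: Bromine adds across the enone and triethylamine removes HBr from the alpha carbon (bromination–dehydrobromination), the standard entry to 2‑bromo enones.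

Step 2
Reactants: 3 2-bromo-3-methylcyclopent-2-en-1-one
Product: 4 6-bromo-7-methyl-1,4-dioxaspiro[4.4]non-6-ene
Conditions: HOCH2CH2OH, p-TsOH·H2O (cat.), benzene, reflux, Dean–Stark trap
Reagents that add atoms: ethane-1,2-diol, OCCO
Why: Acid‑catalysed ketalisation with azeotropic removal of water; the alpha bromine holds the alkene in place, and the ketal turns the vinyl bromide into a masked alpha‑keto vinyl anion.

Step 3
Reactants: 4 6-bromo-7-methyl-1,4-dioxaspiro[4.4]non-6-ene
Product: 6 1-(7-methyl-1,4-dioxaspiro[4.4]non-6-en-6-yl)ethan-1-one, via vinyllithium 5 (not isolated)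
Conditions: t-BuLi (2.05 equiv), THF, −78 °C; then MeC(O)N(OMe)Me, −78 to 0 °C; aq. NH4Cl
Reagents that add atoms: N-methoxy-N-methylacetamide, CC(=O)N(C)OC
Why: Bromine–lithium exchange gives the vinyllithium, and acylation with the Weinreb amide stops at the ketone because the chelated tetrahedral adduct survives until work‑up.

Step 4
Reactants: 6 1-(7-methyl-1,4-dioxaspiro[4.4]non-6-en-6-yl)ethan-1-one
Product: 8 tert-butyl(dimethyl){[1-(7-methyl-1,4-dioxaspiro[4.4]non-6-en-6-yl)ethenyl]oxy}silane, via lithium enolate 7 (not isolated)
Conditions: LiN(iPr)2, THF, −78 °C; then TBSCl, DMPU, −78 °C to rt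
Reagents that add atoms: tert-butyldimethylsilyl chloride, CC(C)(C)[Si](C)(C)Cl
Why: Kinetic deprotonation of the acetyl methyl group gives the cross‑conjugated enolate, and O‑silylation delivers the 2‑siloxydiene; the basic conditions spare the ketal.

Step 5
Reactants: 9 methyl 3-oxobutanoate
Product: 10 methyl 2-diazo-3-oxobutanoate
Conditions: 4-acetamidobenzenesulfonyl azide, Et3N, MeCN, 0 °C to rt
Reagents that add atoms: 4-acetamidobenzenesulfonyl azide, CC(=O)Nc1ccc(cc1)S(=O)(=O)N=[N+]=[N-]
Why: Regitz diazo transfer to the active methylene group.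

Step 6
Reactants: 10 methyl 2-diazo-3-oxobutanoate
Product: 11 methyl 2-diazo-3-hydroxybutanoate (racemic)
Conditions: NaBH4, MeOH, 0 °C
Reagents that add atoms: none
Why: Borohydride reduces only the ketone and leaves the diazo ester intact; the carbinol centre is destroyed in the next step, so the racemate is used.

Step 7
Reactants: 11 methyl 2-diazo-3-hydroxybutanoate
Product: 12 methyl 2-diazobut-3-enoate
Conditions: POCl3, Et3N, CH2Cl2, 0 °C to rt; kept as a cold hexane solution and used at once
Reagents that add atoms: none
Why: Dehydration through the dichlorophosphate gives the vinyldiazoacetate; it is used immediately because it cyclises to a pyrazole on standing.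

Step 8
Reactants: 8 tert-butyl(dimethyl){[1-(7-methyl-1,4-dioxaspiro[4.4]non-6-en-6-yl)ethenyl]oxy}silane; 12 methyl 2-diazobut-3-enoate
Product: 14 methyl (8aS)-4-[(tert-butyldimethylsilyl)oxy]-3,3-(ethylenedioxy)-8a-methyl-1,2,3,5,8,8a-hexahydroazulene-6-carboxylate, via cis-divinylcyclopropane 13 (not isolated)
Conditions: Rh2(R-DOSP)4 (1 mol%), hexanes, −40 °C, 12 (2 equiv) added over 2 h; then toluene, 90 °C
Reagents that add atoms: none
Why: The divalent rhodium catalyst converts 12 into a donor/acceptor vinylcarbenoid that adds in a concerted, asynchronous [2+1] step to the terminal, electron‑rich C6=C7 enol ether of 8 (forming C7–C8 and C6–C8) to give cyclopropane 13 with the vinyl and cyclopentenyl groups cis; this is the tandem cyclopropanation–Cope (formal [4+3]) reaction of vinyldiazoacetates with dienes. The seven‑membered ring then closes by a [3,3]‑sigmatropic shift of the cis‑divinylcyclopropane through a boat transition state, breaking C6–C8 and forming C1–C10. The C1 methyl is the cis substituent of the ring alkene and therefore lies inside the boat, so the shift is expected to need heating. The only stereocentre of 14, quaternary C1, is fixed by the configuration of 13, which the chiral carboxylate ligands set by face selection at the carbenoid and which the boat shift transfers stereospecifically to one face of C1. Site selectivity comes from the substrate, since the tetrasubstituted ring alkene is hindered and less electron‑rich than the siloxy alkene, and a hydrocarbon solvent with the prolinate catalyst favours reaction at the carbenoid carbon over its vinylogous terminus. A trans‑divinyl isomer, if formed, can still reach 14 because the siloxy‑ and ester‑substituted C6–C8 bond opens reversibly on heating.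

Step 9
Reactants: 14 methyl (8aS)-4-[(tert-butyldimethylsilyl)oxy]-3,3-(ethylenedioxy)-8a-methyl-1,2,3,5,8,8a-hexahydroazulene-6-carboxylate
Product: 16 methyl (8aR)-3,3-(ethylenedioxy)-8a-methyl-4-oxo-1,2,3,3a,4,7,8,8a-octahydroazulene-6-carboxylate (C3a epimers), via beta,gamma-unsaturated ketone 15 (not isolated)
Conditions: Bu4NF, AcOH, THF, 0 °C; then DBU (0.5 equiv), CH2Cl2, rt
Reagents that add atoms: none
Why: Buffered fluoride cleaves the silyl enol ether to the C6 ketone, and DBU moves the C8=C9 alkene through the extended enolate to C7=C8, where it is conjugated with both the ketone and the ester. The ring‑fusion centre C5 may epimerise here, which does not matter because it is reset in step 13.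

Step 10
Reactants: 16 methyl (8aR)-3,3-(ethylenedioxy)-8a-methyl-4-oxo-1,2,3,3a,4,7,8,8a-octahydroazulene-6-carboxylate
Product: 17 (8aR)-3,3-(ethylenedioxy)-6-(hydroxymethyl)-8a-methyl-1,2,3,3a,4,7,8,8a-octahydroazulen-4-ol (C3a and C4 epimers)
Conditions: iBu2AlH (5 equiv), CH2Cl2, −78 to −20 °C; aq. KNaC4H4O6 work-up
Reagents that add atoms: none
Why: iBu2AlH reduces the enone 1,2 and the conjugated ester to the primary allylic alcohol. The C6 carbinol formed here only takes the carbonyl out of play, and its configuration is erased in step 16.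

Step 11
Reactants: 17 (8aR)-3,3-(ethylenedioxy)-6-(hydroxymethyl)-8a-methyl-1,2,3,3a,4,7,8,8a-octahydroazulen-4-ol
Product: 19 (8aR)-3,3-(ethylenedioxy)-6,8a-dimethyl-1,2,3,3a,4,7,8,8a-octahydroazulen-4-ol (C3a and C4 epimers), via allylic mesylate 18 (not isolated)
Conditions: MsCl (1.05 equiv), 2,4,6-collidine, CH2Cl2, −10 °C; filtration and solvent switch; LiEt3BH, THF, 0 °C
Reagents that add atoms: none
Why: Collidine‑mediated mesylation selects the primary allylic hydroxyl over the hindered secondary one, and triethylborohydride displaces the primary mesylate directly (SN2), leaving the trisubstituted alkene where it is.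

Step 12
Reactants: 19 (8aR)-3,3-(ethylenedioxy)-6,8a-dimethyl-1,2,3,3a,4,7,8,8a-octahydroazulen-4-ol
Product: 20 (8aR)-3,3-(ethylenedioxy)-6,8a-dimethyl-4-[(triisopropylsilyl)oxy]-1,2,3,3a,4,7,8,8a-octahydroazulene (C3a and C4 epimers)
Conditions: TIPSOTf, 2,6-lutidine, CH2Cl2, −78 to 0 °C
Reagents that add atoms: triisopropylsilyl trifluoromethanesulfonate, CC(C)[Si](OS(=O)(=O)C(F)(F)F)(C(C)C)C(C)C
Why: The silyl triflate silylates the hindered secondary alcohol; the triisopropylsilyl ether is chosen because it withstands the acid of the next step and is a poor leaving group.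

Step 13
Reactants: 20 (8aR)-3,3-(ethylenedioxy)-6,8a-dimethyl-4-[(triisopropylsilyl)oxy]-1,2,3,3a,4,7,8,8a-octahydroazulene
Product: 21 (3aS,8aR)-6,8a-dimethyl-4-[(triisopropylsilyl)oxy]-2,3a,4,7,8,8a-hexahydroazulen-3(1H)-one (C4 epimers)
Conditions: p-TsOH·H2O (0.3 equiv), acetone/H2O (10:1), 45 °C, until the ring-fusion ratio is constant
Reagents that add atoms: water, O
Why: Acid‑catalysed transketalisation frees the C4 ketone. C5–H is now alpha to a cyclopentanone and should equilibrate through the enol to the cis‑fused isomer, the stable junction for a five‑ring ketone beside an angular methyl (as in hydrindan‑1‑ones and 14β‑15‑oxo steroids).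

Step 14
Reactants: 21 (3aS,8aR)-6,8a-dimethyl-4-[(triisopropylsilyl)oxy]-2,3a,4,7,8,8a-hexahydroazulen-3(1H)-one
Product: 22 (3R,3aS,8aR)-6,8a-dimethyl-3-(propan-2-yl)-4-[(triisopropylsilyl)oxy]-1,2,3,3a,4,7,8,8a-octahydroazulen-3-ol (C4 epimers)
Conditions: iPrMgCl, CeCl3 (anhydrous), THF, −78 to 0 °C; aq. NH4Cl
Reagents that add atoms: isopropylmagnesium chloride, CC(C)[Mg]Cl
Why: The organocerium reagent (Imamoto conditions) adds to the hindered, enolisable ketone without enolisation or β‑hydride reduction. It should approach the convex face, anti to the C5–C6 bond, which places the new hydroxyl on the side of the seven‑membered ring as C4 requires.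

Step 15
Reactants: 22 (3R,3aS,8aR)-6,8a-dimethyl-3-(propan-2-yl)-4-[(triisopropylsilyl)oxy]-1,2,3,3a,4,7,8,8a-octahydroazulen-3-ol
Product: 23 (3R,3aS,8aR)-6,8a-dimethyl-3-(propan-2-yl)-1,2,3,3a,4,7,8,8a-octahydroazulene-3,4-diol (C4 epimers)
Conditions: Bu4NF, THF, rt to 40 °C; aq. NH4Cl
Reagents that add atoms: none
Why: Fluoride cleaves the silyl ether; nothing else in the molecule is sensitive to it.

Step 16
Reactants: 23 (3R,3aS,8aR)-6,8a-dimethyl-3-(propan-2-yl)-1,2,3,3a,4,7,8,8a-octahydroazulene-3,4-diol
Product: 24 (3R,3aR,8aR)-3-hydroxy-6,8a-dimethyl-3-(propan-2-yl)-2,3,3a,7,8,8a-hexahydroazulen-4(1H)-one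
Conditions: Dess–Martin periodinane, NaHCO3, CH2Cl2, 0 °C to rt
Reagents that add atoms: none
Why: Dess–Martin oxidation converts both C6 epimers into the same enone and leaves the tertiary alcohol untouched; the buffered, near‑neutral conditions avoid retro‑aldol cleavage, dehydration and epimerisation at C5.

Step 17
Reactants: 24 (3R,3aR,8aR)-3-hydroxy-6,8a-dimethyl-3-(propan-2-yl)-2,3,3a,7,8,8a-hexahydroazulen-4(1H)-one
Product: 25 (3R,3aS,4R,8aR)-6,8a-dimethyl-3-(propan-2-yl)-1,2,3,3a,4,7,8,8a-octahydroazulene-3,4-diol
Conditions: Et2BOMe, THF/MeOH (4:1), −78 °C; NaBH4, −78 °C; then repeated evaporation from MeOH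
Reagents that add atoms: none
Why: Narasaka–Prasad chelation‑controlled reduction: boron bridges the C4 hydroxyl and the C6 carbonyl, and only hydride attack from the face of H‑5 keeps the six‑membered chelate chair‑like. This gives the diol with both oxygens on the same side (C6 as required) by 1,2‑reduction of the enone.

Step 18
Reactants: 26 3-hydroxy-4-methoxybenzoic acid
Product: 28 3-[(tert-butyldimethylsilyl)oxy]-4-methoxybenzoic acid, via bis-silylated acid 27 (not isolated)
Conditions: TBSCl (2.5 equiv), imidazole, DMF, rt; then AcOH/THF/H2O (3:1:1), rt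
Reagents that add atoms: tert-butyldimethylsilyl chloride, CC(C)(C)[Si](C)(C)Cl
Why: Both acidic hydroxyls are silylated, and the much more labile silyl ester is then hydrolysed selectively, leaving the aryl silyl ether.

Step 19
Reactants: 25 (3R,3aS,4R,8aR)-6,8a-dimethyl-3-(propan-2-yl)-1,2,3,3a,4,7,8,8a-octahydroazulene-3,4-diol; 28 3-[(tert-butyldimethylsilyl)oxy]-4-methoxybenzoic acid
Product: 29 (3R,3aS,4R,8aR)-3-hydroxy-6,8a-dimethyl-3-(propan-2-yl)-1,2,3,3a,4,7,8,8a-octahydroazulen-4-yl 3-[(tert-butyldimethylsilyl)oxy]-4-methoxybenzoate
Conditions: EDC·HCl, DMAP, CH2Cl2, rt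
Reagents that add atoms: none
Why: Steglich esterification acylates the secondary allylic hydroxyl with retention at C6; the tertiary hydroxyl is too hindered to compete.

Step 20
Reactants: 29 (3R,3aS,4R,8aR)-3-hydroxy-6,8a-dimethyl-3-(propan-2-yl)-1,2,3,3a,4,7,8,8a-octahydroazulen-4-yl 3-[(tert-butyldimethylsilyl)oxy]-4-methoxybenzoate
Product: 30 (3R,3aS,4R,8aR)-3-hydroxy-6,8a-dimethyl-3-(propan-2-yl)-1,2,3,3a,4,7,8,8a-octahydroazulen-4-yl 3-hydroxy-4-methoxybenzoate
Conditions: Bu4NF, AcOH, THF, 0 °C
Reagents that add atoms: none
Why: Fluoride cleaves the aryl silyl ether rapidly; acetic acid buffers the phenoxide so that the allylic benzoate and the tertiary alcohol are not disturbed.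

## Compound list

1 | 3-methylcyclopent-2-en-1-one | CC1=CC(=O)CC1 | starting material
2 | trans-2,3-dibromo-3-methylcyclopentan-1-one (racemic) | C[C@]1(Br)CCC(=O)[C@@H]1Br | intermediate
3 | 2-bromo-3-methylcyclopent-2-en-1-one | CC1=C(Br)C(=O)CC1 | intermediate
4 | 6-bromo-7-methyl-1,4-dioxaspiro[4.4]non-6-ene | CC1=C(Br)C2(CC1)OCCO2 | intermediate
5 | (7-methyl-1,4-dioxaspiro[4.4]non-6-en-6-yl)lithium | [Li]C1=C(C)CCC12OCCO2 | intermediate
6 | 1-(7-methyl-1,4-dioxaspiro[4.4]non-6-en-6-yl)ethan-1-one | CC(=O)C1=C(C)CCC12OCCO2 | intermediate
7 | lithium 1-(7-methyl-1,4-dioxaspiro[4.4]non-6-en-6-yl)ethen-1-olate | [Li]OC(=C)C1=C(C)CCC12OCCO2 | intermediate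
8 | tert-butyl(dimethyl){[1-(7-methyl-1,4-dioxaspiro[4.4]non-6-en-6-yl)ethenyl]oxy}silane | C=C(O[Si](C)(C)C(C)(C)C)C1=C(C)CCC12OCCO2 | intermediate
9 | methyl 3-oxobutanoate (methyl acetoacetate) | COC(=O)CC(C)=O | starting material
10 | methyl 2-diazo-3-oxobutanoate | COC(=O)C(=[N+]=[N-])C(C)=O | intermediate
11 | methyl 2-diazo-3-hydroxybutanoate (racemic) | COC(=O)C(=[N+]=[N-])C(C)O | intermediate
12 | methyl 2-diazobut-3-enoate | C=CC(=[N+]=[N-])C(=O)OC | intermediate
13 | methyl (1R,2S)-2-[(tert-butyldimethylsilyl)oxy]-1-ethenyl-2-(7-methyl-1,4-dioxaspiro[4.4]non-6-en-6-yl)cyclopropane-1-carboxylate | C=C[C@]1(C(=O)OC)C[C@]1(O[Si](C)(C)C(C)(C)C)C2=C(C)CCC23OCCO3 | intermediate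
14 | methyl (8aS)-4-[(tert-butyldimethylsilyl)oxy]-3,3-(ethylenedioxy)-8a-methyl-1,2,3,5,8,8a-hexahydroazulene-6-carboxylate | COC(=O)C1=CC[C@]2(C)CCC3(OCCO3)C2=C(O[Si](C)(C)C(C)(C)C)C1 | intermediate
15 | methyl (8aS)-3,3-(ethylenedioxy)-8a-methyl-4-oxo-1,2,3,3a,4,5,8,8a-octahydroazulene-6-carboxylate (C3a epimers) | COC(=O)C1=CC[C@]2(C)CCC3(OCCO3)C2C(=O)C1 | intermediate
16 | methyl (8aR)-3,3-(ethylenedioxy)-8a-methyl-4-oxo-1,2,3,3a,4,7,8,8a-octahydroazulene-6-carboxylate (C3a epimers) | COC(=O)C1=CC(=O)C2C3(OCCO3)CC[C@@]2(C)CC1 | intermediate
17 | (8aR)-3,3-(ethylenedioxy)-6-(hydroxymethyl)-8a-methyl-1,2,3,3a,4,7,8,8a-octahydroazulen-4-ol (C3a and C4 epimers) | OCC1=CC(O)C2C3(OCCO3)CC[C@@]2(C)CC1 | intermediate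
18 | [(8aR)-3,3-(ethylenedioxy)-4-hydroxy-8a-methyl-1,2,3,3a,4,7,8,8a-octahydroazulen-6-yl]methyl methanesulfonate (C3a and C4 epimers) | CS(=O)(=O)OCC1=CC(O)C2C3(OCCO3)CC[C@@]2(C)CC1 | intermediate
19 | (8aR)-3,3-(ethylenedioxy)-6,8a-dimethyl-1,2,3,3a,4,7,8,8a-octahydroazulen-4-ol (C3a and C4 epimers) | CC1=CC(O)C2C3(OCCO3)CC[C@@]2(C)CC1 | intermediate
20 | (8aR)-3,3-(ethylenedioxy)-6,8a-dimethyl-4-[(triisopropylsilyl)oxy]-1,2,3,3a,4,7,8,8a-octahydroazulene (C3a and C4 epimers) | CC1=CC(O[Si](C(C)C)(C(C)C)C(C)C)C2C3(OCCO3)CC[C@@]2(C)CC1 | intermediate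
21 | (3aS,8aR)-6,8a-dimethyl-4-[(triisopropylsilyl)oxy]-2,3a,4,7,8,8a-hexahydroazulen-3(1H)-one (cis-fused; C4 epimers) | CC1=CC(O[Si](C(C)C)(C(C)C)C(C)C)[C@H]2C(=O)CC[C@@]2(C)CC1 | intermediate
22 | (3R,3aS,8aR)-6,8a-dimethyl-3-(propan-2-yl)-4-[(triisopropylsilyl)oxy]-1,2,3,3a,4,7,8,8a-octahydroazulen-3-ol (C4 epimers) | CC1=CC(O[Si](C(C)C)(C(C)C)C(C)C)[C@H]2[C@](O)(C(C)C)CC[C@@]2(C)CC1 | intermediate
23 | (3R,3aS,8aR)-6,8a-dimethyl-3-(propan-2-yl)-1,2,3,3a,4,7,8,8a-octahydroazulene-3,4-diol (C4 epimers) | CC1=CC(O)[C@H]2[C@](O)(C(C)C)CC[C@@]2(C)CC1 | intermediate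
24 | (3R,3aR,8aR)-3-hydroxy-6,8a-dimethyl-3-(propan-2-yl)-2,3,3a,7,8,8a-hexahydroazulen-4(1H)-one | CC1=CC(=O)[C@H]2[C@](O)(C(C)C)CC[C@@]2(C)CC1 | intermediate
25 | (3R,3aS,4R,8aR)-6,8a-dimethyl-3-(propan-2-yl)-1,2,3,3a,4,7,8,8a-octahydroazulene-3,4-diol | CC1=C[C@@H](O)[C@H]2[C@](O)(C(C)C)CC[C@@]2(C)CC1 | intermediate
26 | 3-hydroxy-4-methoxybenzoic acid (isovanillic acid) | COc1ccc(C(=O)O)cc1O | starting material
27 | tert-butyldimethylsilyl 3-[(tert-butyldimethylsilyl)oxy]-4-methoxybenzoate | COc1ccc(C(=O)O[Si](C)(C)C(C)(C)C)cc1O[Si](C)(C)C(C)(C)C | intermediate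
28 | 3-[(tert-butyldimethylsilyl)oxy]-4-methoxybenzoic acid | COc1ccc(C(=O)O)cc1O[Si](C)(C)C(C)(C)C | intermediate
29 | (3R,3aS,4R,8aR)-3-hydroxy-6,8a-dimethyl-3-(propan-2-yl)-1,2,3,3a,4,7,8,8a-octahydroazulen-4-yl 3-[(tert-butyldimethylsilyl)oxy]-4-methoxybenzoate | COc1ccc(C(=O)O[C@@H]2C=C(C)CC[C@]3(C)CC[C@@](O)(C(C)C)[C@H]23)cc1O[Si](C)(C)C(C)(C)C | intermediate
30 | (3R,3aS,4R,8aR)-3-hydroxy-6,8a-dimethyl-3-(propan-2-yl)-1,2,3,3a,4,7,8,8a-octahydroazulen-4-yl 3-hydroxy-4-methoxybenzoate | COc1ccc(C(=O)O[C@@H]2C=C(C)CC[C@]3(C)CC[C@@](O)(C(C)C)[C@H]23)cc1O | target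

## Step count and risks

Total: 20 steps. Longest linear sequence: 16 steps (steps 1–4, 8–17, 19 and 20, from 3‑methylcyclopent‑2‑en‑1‑one). Steps 5–7 and 18 are side branches.

**Step 8 (key step).** The most likely failure is loss of fidelity between cyclopropanation and rearrangement. A 1,1‑disubstituted siloxy alkene may place the cyclopentenyl group partly trans to the vinyl group, and the Cope shift is slowed by the inside methyl at a fully substituted terminus. The donor–acceptor cyclopropane then has time to open heterolytically at C6–C8. That path erodes enantiomeric purity on re‑closure and leaks into a formal [3+2] cyclopentene or into vinylogous alkylation products. The fallback removes the acceptor before the rearrangement. It sets out from 13, isolated at or below room temperature. iBu2AlH reduces the ester to the cyclopropylmethanol F1, which can no longer ionise. Heating in toluene rearranges it to the hydroxymethyl cycloheptadiene F2. MnO2 oxidises F2 to the enal F3. Bu4NF/AcOH followed by DBU, as in step 9, gives the conjugated keto enal F4. iBu2AlH reduction of F4 returns to the route at 17.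

**Step 13.** The ring‑fusion epimerisation may be incomplete, or the enol may expel the allylic silyloxy group from C6 (β‑elimination to the cross‑conjugated dienone), because the conditions that enolise C5 also activate that leaving group. The fallback changes the protecting group and the mode of equilibration. It sets out from 19. NaH and 4‑methoxybenzyl chloride give the 4‑methoxybenzyl ether F5, whose alkoxide is a much poorer leaving group. PPTS in wet acetone removes the ketal, and K2CO3 in MeOH equilibrates C5 through the enolate to the cis‑fused ketone F6. iPrMgCl/CeCl3 gives the carbinol F7, and DDQ in buffered wet CH2Cl2 removes the ether, returning to the route at 23.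

**Step 14.** Addition of a secondary Grignard reagent to a hindered cyclopentanone may stall through enolisation or hydride transfer, and the angular methyl on the convex face may lower the facial preference. The fallback uses a smaller sp2 nucleophile and sets out from 21. CH2=C(CH3)MgBr with CeCl3 gives the isopropenyl carbinol F8. Hydrogenation with RhCl(PPh3)3 saturates the 1,1‑disubstituted alkene selectively beside the trisubstituted ring alkene and returns to the route at 22.

**Step 17.** Hydride may be delivered to the wrong face of C6 if the tertiary hydroxyl does not form the boron chelate, or if the angular methyl blocks the face of H‑5. The fallback accepts that outcome and sets out from 24. The reduction then gives the C6‑epimeric diol F9. Mitsunobu esterification of F9 with acid 28 (PPh3, diisopropyl azodicarboxylate, THF) inverts C6 while forming the ester and returns to the route at 29, bypassing step 19.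

**Step 11.** Sulfonylation may not discriminate fully between the two allylic hydroxyls, or hydride may attack with allylic transposition, because both alcohols are allylic and the substrate is an epimer mixture. The fallback protects first and sets out from 16. NaBH4/CeCl3 gives the hydroxy ester F10. TIPSOTf/2,6‑lutidine gives the silyloxy ester F11. iBu2AlH gives the primary allylic alcohol F12. MsCl/Et3N followed by LiEt3BH returns to the route at 20.

## Further compounds

F1 | step 8 | [(1S,2R)-2-[(tert-butyldimethylsilyl)oxy]-1-ethenyl-2-(7-methyl-1,4-dioxaspiro[4.4]non-6-en-6-yl)cyclopropyl]methanol | C=C[C@]1(CO)C[C@]1(O[Si](C)(C)C(C)(C)C)C2=C(C)CCC23OCCO3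
F2 | step 8 | [(8aS)-4-[(tert-butyldimethylsilyl)oxy]-3,3-(ethylenedioxy)-8a-methyl-1,2,3,5,8,8a-hexahydroazulen-6-yl]methanol | OCC1=CC[C@]2(C)CCC3(OCCO3)C2=C(O[Si](C)(C)C(C)(C)C)C1
F3 | step 8 | (8aS)-4-[(tert-butyldimethylsilyl)oxy]-3,3-(ethylenedioxy)-8a-methyl-1,2,3,5,8,8a-hexahydroazulene-6-carbaldehyde | O=CC1=CC[C@]2(C)CCC3(OCCO3)C2=C(O[Si](C)(C)C(C)(C)C)C1
F4 | step 8 | (8aR)-3,3-(ethylenedioxy)-8a-methyl-4-oxo-1,2,3,3a,4,7,8,8a-octahydroazulene-6-carbaldehyde (C3a epimers) | O=CC1=CC(=O)C2C3(OCCO3)CC[C@@]2(C)CC1
F5 | step 13 | (8aR)-3,3-(ethylenedioxy)-4-[(4-methoxybenzyl)oxy]-6,8a-dimethyl-1,2,3,3a,4,7,8,8a-octahydroazulene (C3a and C4 epimers) | CC1=CC(OCc2ccc(OC)cc2)C2C3(OCCO3)CC[C@@]2(C)CC1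
F6 | step 13 | (3aS,8aR)-4-[(4-methoxybenzyl)oxy]-6,8a-dimethyl-2,3a,4,7,8,8a-hexahydroazulen-3(1H)-one (C4 epimers) | CC1=CC(OCc2ccc(OC)cc2)[C@H]2C(=O)CC[C@@]2(C)CC1
F7 | step 13 | (3R,3aS,8aR)-4-[(4-methoxybenzyl)oxy]-6,8a-dimethyl-3-(propan-2-yl)-1,2,3,3a,4,7,8,8a-octahydroazulen-3-ol (C4 epimers) | CC1=CC(OCc2ccc(OC)cc2)[C@H]2[C@](O)(C(C)C)CC[C@@]2(C)CC1
F8 | step 14 | (3S,3aS,8aR)-6,8a-dimethyl-3-(prop-1-en-2-yl)-4-[(triisopropylsilyl)oxy]-1,2,3,3a,4,7,8,8a-octahydroazulen-3-ol (C4 epimers) | CC1=CC(O[Si](C(C)C)(C(C)C)C(C)C)[C@H]2[C@](O)(C(C)=C)CC[C@@]2(C)CC1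
F9 | step 17 | (3R,3aS,4S,8aR)-6,8a-dimethyl-3-(propan-2-yl)-1,2,3,3a,4,7,8,8a-octahydroazulene-3,4-diol | CC1=C[C@H](O)[C@H]2[C@](O)(C(C)C)CC[C@@]2(C)CC1
F10 | step 11 | methyl (8aR)-3,3-(ethylenedioxy)-4-hydroxy-8a-methyl-1,2,3,3a,4,7,8,8a-octahydroazulene-6-carboxylate (C3a and C4 epimers) | COC(=O)C1=CC(O)C2C3(OCCO3)CC[C@@]2(C)CC1
F11 | step 11 | methyl (8aR)-3,3-(ethylenedioxy)-8a-methyl-4-[(triisopropylsilyl)oxy]-1,2,3,3a,4,7,8,8a-octahydroazulene-6-carboxylate (C3a and C4 epimers) | COC(=O)C1=CC(O[Si](C(C)C)(C(C)C)C(C)C)C2C3(OCCO3)CC[C@@]2(C)CC1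
F12 | step 11 | [(8aR)-3,3-(ethylenedioxy)-8a-methyl-4-[(triisopropylsilyl)oxy]-1,2,3,3a,4,7,8,8a-octahydroazulen-6-yl]methanol (C3a and C4 epimers) | OCC1=CC(O[Si](C(C)C)(C(C)C)C(C)C)C2C3(OCCO3)CC[C@@]2(C)CC1
A1 | alternative 1 | cis-fused 6,8a-dimethyl-3-(propan-2-yl)-1,2,3,3a,6,7,8,8a-octahydroazulen-3-ol | C1=C[C@H](C)CC[C@]2(C)CC[C@@](O)(C(C)C)[C@H]12
A2 | alternative 1 | (E)-6-methyl-1-(trans-2-methylcyclopropyl)-3-(propan-2-yl)hepta-1,6-dien-3-ol | C=C(C)CC[C@@](O)(C(C)C)/C=C/[C@@H]1C[C@H]1C
A3 | alternative 2 | cis-fused 7-(3-bromo-2-methylpropyl)-1-methyl-4-(propan-2-yl)-4-[(triethylsilyl)oxy]bicyclo[3.2.0]heptan-6-one | O=C1[C@@H](C[C@H](C)CBr)[C@]2(C)CC[C@@](O[Si](CC)(CC)CC)(C(C)C)[C@H]12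
A4 | alternative 2 | (4S)-5-bromo-4-methyl-1-(pyrrolidin-1-yl)pentan-1-one | O=C(CC[C@H](C)CBr)N1CCCC1
A5 | alternative 2 | triethyl{[(1R)-3-methyl-1-(propan-2-yl)cyclopent-2-en-1-yl]oxy}silane | CC1=C[C@](O[Si](CC)(CC)CC)(C(C)C)CC1
A6 | alternative 3 | cis-fused 4-[(tert-butyldimethylsilyl)oxy]-6,8a-dimethyl-3a,4,7,8-tetrahydroazulen-3(8aH)-one (C4 epimer of the target series) | CC(C)(C)[Si](C)(C)O[C@H]1C=C(C)CC[C@]2(C)C=CC(=O)[C@H]12
A7 | alternative 3 | (E)-1-{7-[(tert-butyldimethylsilyl)oxy]-2,5-dimethylcyclohepta-1,5-dien-1-yl}-3-(trimethylsilyl)prop-2-en-1-one | C[Si](C)(C)/C=C/C(=O)C1=C(C)CCC(C)=C[C@@H]1O[Si](C)(C)C(C)(C)C
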